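## Retrosynthetic overview

1. Target 14 ⇒ diol 11 + O-acetylvanillic acid 12 (acylation of the secondary C6–OH). Daucane locants: C1 methyl-bearing ring-fusion carbon, C4 isopropyl carbinol, C5 ring-fusion CH, C6 ester carbon, C10 ketone.
2. 11 ⇒ acyclic keto aldehyde 9 by a one-flask double aldol: C4–C5 closes the cyclopentane (aldehyde enamine onto the isopropyl ketone), then C6–C7 closes the cycloheptenone (vinylogous aldol of the 3-methylbut-2-enoyl dienolate onto the new aldehyde). C4, C5 and C6 are set relative to C1.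
3. 9 ⇒ cyclohexene 8 by ozonolysis; the six-membered ring only carries the masked 1,6-keto aldehyde.
4. 8 ⇒ aldehyde 5 ⇒ methacrolein 4 + diene 3 (catalytic asymmetric Diels–Alder sets C1, the only stereocentre carried); 3 ⇒ 3-methylbut-1-yne 1 + ethylene 2.
5. Ring order: cyclohexene (temporary) → opened → five-membered ring → seven-membered ring, the last two in the same operation.

Assumption: the (S)-oxazaborolidinium catalyst is taken to give (S)-5, as it does for 2-substituted acroleins with isoprene-type dienes (the mirror-image catalyst is used if the rotation of 5 shows the opposite sense), and 12 is taken as a catalogue compound.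

## Route

Step 1
Reactants: 1 3-methylbut-1-yne; 2 ethylene
Product: 3 2-(propan-2-yl)buta-1,3-diene
Conditions: RuCl2(=CHPh)(H2IMes)(PCy3) (second-generation Grubbs catalyst, 2 mol %), ethylene (4 atm), PhCl, 40 °C; diene distilled out
Reagents that add atoms: ethylene 2, C=C
Why: Ethylene–alkyne cross-enyne metathesis: the ruthenium methylidene adds to the terminal alkyne and ethylene releases the vinylcarbene, giving the 2-substituted 1,3-diene with no by-product.

Step 2
Reactants: 3 2-(propan-2-yl)buta-1,3-diene; 4 methacrolein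
Product: 5 (1S)-1-methyl-4-(propan-2-yl)cyclohex-3-ene-1-carbaldehyde
Conditions: (S)-o-tolyl-CBS oxazaborolidine·Tf2NH (10 mol %), CH2Cl2, −78 → −40 °C
Reagents that add atoms: methacrolein 4, CC(=C)C=O
Why: Chiral Lewis-acid-catalysed Diels–Alder reaction: the 2-alkyl diene gives the 1,4-("para") adduct and the oxazaborolidinium shields one face of the s-trans enal, setting the quaternary centre as S.

Step 3
Reactants: 5 (1S)-1-methyl-4-(propan-2-yl)cyclohex-3-ene-1-carbaldehyde; 6 (2-methylprop-1-en-1-yl)magnesium bromide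
Product: 7 3-methyl-1-[(1S)-1-methyl-4-(propan-2-yl)cyclohex-3-en-1-yl]but-2-en-1-ol (both carbinol epimers)
Conditions: THF, 0 °C → rt; then H2O
Reagents that add atoms: (2-methylprop-1-en-1-yl)magnesium bromide 6, CC(C)=C[Mg]Br
Why: Grignard 1,2-addition to a non-enolisable aldehyde; the new carbinol centre is removed in the next step, so its configuration does not matter.

Step 4
Reactants: 7 3-methyl-1-[(1S)-1-methyl-4-(propan-2-yl)cyclohex-3-en-1-yl]but-2-en-1-ol
Product: 8 3-methyl-1-[(1S)-1-methyl-4-(propan-2-yl)cyclohex-3-en-1-yl]but-2-en-1-one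
Conditions: Dess–Martin periodinane, CH2Cl2, 0 °C → rt
Reagents that add atoms: none
Why: Dess–Martin oxidation of the allylic alcohol gives the enone; the quaternary centre has no α-hydrogen and cannot epimerise.

Step 5
Reactants: 8 3-methyl-1-[(1S)-1-methyl-4-(propan-2-yl)cyclohex-3-en-1-yl]but-2-en-1-one
Product: 9 (3S)-3,7-dimethyl-3-(3-methylbut-2-enoyl)-6-oxooctanal
Conditions: O3 (about 1.0 equiv, Sudan Red 7B end-point), CH2Cl2, −78 °C; then PPh3, −78 °C → rt
Reagents that add atoms: ozone, [O-][O+]=O
Why: Ozonolysis with reductive work-up: electrophilic ozone reacts much faster with the electron-rich trisubstituted ring alkene than with the electron-poor enone alkene, unmasking the aldehyde (C6) and the isopropyl ketone (C4) without touching C1.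

Step 6
Reactants: 9 (3S)-3,7-dimethyl-3-(3-methylbut-2-enoyl)-6-oxooctanal
Product: 11 (1R,3aS,8R,8aS)-1,8-dihydroxy-3a,6-dimethyl-1-(propan-2-yl)-2,3,3a,7,8,8a-hexahydroazulen-4(1H)-one, via hydroxy aldehyde 10 (not isolated)
Conditions: D-proline (20 mol %), CH2Cl2, 23 °C; then THF, −78 °C, LiN(SiMe3)2 (2.3 equiv), −78 → −20 °C; AcOH
Reagents that add atoms: none
Why: Proposed new method: a one-flask double aldol in which D-proline turns the aldehyde into its enamine, which closes the five-membered ring onto the isopropyl ketone (closest known reaction: proline-catalysed enolexo aldolisation of keto aldehydes; the hydrogen-bonded transition state puts C4–OH cis to the formyl group, and catalyst control puts the formyl group trans to the acyl group on C1), after which LiN(SiMe3)2 forms the lithium alkoxide and the γ-dienolate of the 3-methylbut-2-enoyl ketone, which adds through its γ-carbon to the lithium-chelated aldehyde (intramolecular vinylogous aldol, a known reaction type); α-attack would give a strained trans-fused diquinane and is reversible, and the lithium bridge between O4 and the aldehyde oxygen leads to the 1,3-syn diol, that is the 6R alcohol of the trans-fused hydroazulenone.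

Step 7
Reactants: 11 (1R,3aS,8R,8aS)-1,8-dihydroxy-3a,6-dimethyl-1-(propan-2-yl)-2,3,3a,7,8,8a-hexahydroazulen-4(1H)-one; 12 4-acetoxy-3-methoxybenzoic acid
Product: 14 (3R,3aS,4R,8aS)-3-hydroxy-6,8a-dimethyl-8-oxo-3-(propan-2-yl)-1,2,3,3a,4,5,8,8a-octahydroazulen-4-yl 4-hydroxy-3-methoxybenzoate, via O-acetyl ester 13 (not isolated)
Conditions: DCC, DMAP (cat.), CH2Cl2, 0 °C → rt; then pyrrolidine (3 equiv), 0 °C
Reagents that add atoms: 4-acetoxy-3-methoxybenzoic acid 12, COc1cc(C(=O)O)ccc1OC(C)=O
Why: Steglich esterification acylates only the secondary C6–OH (the tertiary C4–OH is inert) with retention, and pyrrolidine then cleaves the phenolic acetate by aminolysis far faster than it attacks the alkyl benzoate, without strong base that could eliminate the δ-acyloxy enone.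

## Compound list

1 | 3-methylbut-1-yne | CC(C)C#C | starting material
2 | ethylene | C=C | starting material
3 | 2-(propan-2-yl)buta-1,3-diene | C=CC(=C)C(C)C | intermediate
4 | methacrolein (2-methylprop-2-enal) | CC(=C)C=O | starting material
5 | (1S)-1-methyl-4-(propan-2-yl)cyclohex-3-ene-1-carbaldehyde | O=C[C@@]1(C)CCC(C(C)C)=CC1 | intermediate
6 | (2-methylprop-1-en-1-yl)magnesium bromide | CC(C)=C[Mg]Br | starting material
7 | 3-methyl-1-[(1S)-1-methyl-4-(propan-2-yl)cyclohex-3-en-1-yl]but-2-en-1-ol (both carbinol epimers) | CC(C)=CC(O)[C@@]1(C)CCC(C(C)C)=CC1 | intermediate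
8 | 3-methyl-1-[(1S)-1-methyl-4-(propan-2-yl)cyclohex-3-en-1-yl]but-2-en-1-one | CC(C)=CC(=O)[C@@]1(C)CCC(C(C)C)=CC1 | intermediate
9 | (3S)-3,7-dimethyl-3-(3-methylbut-2-enoyl)-6-oxooctanal | CC(C)=CC(=O)[C@@](C)(CCC(=O)C(C)C)CC=O | intermediate
10 | (1R,2R,5S)-2-hydroxy-5-methyl-5-(3-methylbut-2-enoyl)-2-(propan-2-yl)cyclopentane-1-carbaldehyde | CC(C)=CC(=O)[C@@]1(C)CC[C@@](O)(C(C)C)[C@@H]1C=O | intermediate
11 | (1R,3aS,8R,8aS)-1,8-dihydroxy-3a,6-dimethyl-1-(propan-2-yl)-2,3,3a,7,8,8a-hexahydroazulen-4(1H)-one | O[C@@H]1CC(C)=CC(=O)[C@@]2(C)CC[C@@](O)(C(C)C)[C@H]12 | intermediate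
12 | 4-acetoxy-3-methoxybenzoic acid | COc1cc(C(=O)O)ccc1OC(C)=O | starting material
13 | (3R,3aS,4R,8aS)-3-hydroxy-6,8a-dimethyl-8-oxo-3-(propan-2-yl)-1,2,3,3a,4,5,8,8a-octahydroazulen-4-yl 4-acetoxy-3-methoxybenzoate | COc1cc(C(=O)O[C@@H]2CC(C)=CC(=O)[C@@]3(C)CC[C@@](O)(C(C)C)[C@H]23)ccc1OC(C)=O | intermediate
14 | (3R,3aS,4R,8aS)-3-hydroxy-6,8a-dimethyl-8-oxo-3-(propan-2-yl)-1,2,3,3a,4,5,8,8a-octahydroazulen-4-yl 4-hydroxy-3-methoxybenzoate | COc1cc(C(=O)O[C@@H]2CC(C)=CC(=O)[C@@]3(C)CC[C@@](O)(C(C)C)[C@H]23)ccc1O | target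

## Step count and risks

Total step count: 7. Longest linear sequence: 7 steps (1 → 14).

**Step 6 (double aldol), the most likely to fail.** Possible failures are dehydration of 10 to the enal, a wrong C5 or C6 configuration, or stalling as the aldehyde enolate.

**Step 2 (asymmetric Diels–Alder).** The ee or the sense of induction with this new diene may fall short. The fallback sets out from 3 and 4 and comes back at 5. MeAlCl2 (20 mol %) in CH2Cl2 at −78 °C gives the same regiochemistry without enantiocontrol, affording the racemic aldehyde F1, which is resolved by preparative chiral SFC to give 5.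

**Step 5 (chemoselective ozonolysis).** Over-oxidation of the enone alkene is the concern. The fallback sets out from 8 and comes back at 9. mCPBA with NaHCO3 in CH2Cl2 at 0 °C epoxidises only the nucleophilic ring alkene (peracids leave the enone alone), giving the ring epoxide F2 as two diastereomers, both usable. H5IO6 in THF/H2O cleaves the epoxide directly to keto aldehyde 9.

## Further compounds

F1 | step 2 | racemic 1-methyl-4-(propan-2-yl)cyclohex-3-ene-1-carbaldehyde | O=CC1(C)CCC(C(C)C)=CC1
F2 | step 5 | 3-methyl-1-[(4S)-4-methyl-1-(propan-2-yl)-7-oxabicyclo[4.1.0]heptan-4-yl]but-2-en-1-one (both epoxide diastereomers) | CC(C)=CC(=O)[C@@]1(C)CCC2(C(C)C)OC2C1
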